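1. I began from time: north-east's first nucleophile arrived over 10 h, and I asked how that stood against the life of the substrate.

| flask | substrate | first nucleophile | solid second nucleophile | remark | time |
|---|---|---|---|---|---|
| amber | 0.020 M | 0.060 M | 0.040 M | run made earlier |  |
| green | 0.020 M | 0.030 M | 0.040 M | run made earlier |  |
| north-east | 0.020 M | 0.0600 M (fed, over 10 h) | 0.0400 M | all else is in the flask from the start; the feed brings no volume worth counting | 25 h |
| south | 0.020 M | 0.0600 M | 0.0400 M | everything together at the start | 25 h |
| south-west | 0.020 M (fed, over 10 h) | 0.0600 M | 0.0400 M | all else is in the flask from the start; the feed brings no volume worth counting | 25 h |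

| run | time / h | other capture product / % | target / % |
|---|---|---|---|
| amber | 2.00 | 22 | 32 |
| amber | 6.00 | 43 | 40 |
| amber | 12.0 | 49 | 45 |
| amber | 20.0 | 50 | 44 |
| amber | 25.0 | 50 | 45 |
| green | 1.50 | 22 | 20 |
| green | 3.00 | 38 | 26 |
| green | 5.00 | 54 | 26 |
| green | 6.00 | 54 | 28 |
| green | 8.00 | 60 | 30 |

(readings scatter by 1.5 percentage points)

- at the start none of the solid second nucleophile is in solution

- the flask with the highest amount of other capture product, in percent of the substrate charged ("all alike" if they lie within 1.5 percentage points) (north-east / south / south-west / all alike)
- final other capture product, as a percentage of the substrate charged, in north-east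
- final other capture product, as a percentage of the substrate charged, in south
- final other capture product, as a percentage of the substrate charged, in south-west

2. I divided the rate of the other capture by the rate of the target capture and took the product ratio to go with the first nucleophile present, though time stayed in it, for amber's ratio moved at one charge. The bench rule is that this ratio runs inversely with the first nucleophile charged. Amber ended at a ratio of 1.11 after 25.0 h, and green's last reading, after 8.00 h, gave 2.00, a factor of 1.80 for a factor of 2.00 in the charge, so the rule held roughly. So I carried the tie fraction, the late product ratio times the fraction of the 0.0600 M charge present. Amber read 1.11, and green read 1.00.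

3. The rule treats the charge as present, so its border is the feed time over the substrate's life. Amber's products stood at 54.0% after 2.00 h, which reads as a life of 2.58 h. In north-east the feed ran longer, so one life in, the substrate met a fraction of 0.258 of the charge. My ratio for north-east was therefore 4.30, and with amber's 95.0% captured, I reckoned 77.1% other capture product. South repeats amber, at 50%. South-west keeps the full charge, so the rule puts it with south, but amber's ratio rose from 0.688 to 1.11, so I placed it above south without a figure.

4. The forecast chose north-east, with 79% there, 50% in south and 65% in south-west: “Feeding the first nucleophile keeps it scarce during the main conversion”. My north-east figure lay lower.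

5. The flasks gave 79.0% in north-east, 49.9% in south and 61.7% in south-west.

    substrate → intermediate (k = 0.380 h⁻¹)
    solid second nucleophile ⇌ second nucleophile, rate k2*(cs2 - [second nucleophile]) while solid is left; crystals form when [second nucleophile] > cs2 (solubility = 16.0 mM, k = 0.690 h⁻¹)
    substrate ⇌ dormant form (K = 1.60, k = 0.0370 h⁻¹)
    first nucleophile + intermediate → target (k = 150 M⁻¹ h⁻¹)
    second nucleophile + intermediate → other capture product (k = 1200 M⁻¹ h⁻¹)

6. North-east ended with 15.2% target, a ratio of 5.19, and the tie fraction turns that into 0.214 of the charge met. For the neighbour of south charged with 0.24 M of first nucleophile, the tie fraction gave a ratio of 0.278. That flask held 22.5% other capture product against 71.6% target, a ratio of 0.314.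

(The earlier runs and the new flask were generated by integration from invented constants, and the scatter is random.)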